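**Plan**

- Retrosynthesis: the aryl silyl ether is cut last. Then the bonds O1–C7a and C2–C3 of the dihydrofuran ring are cut together, giving a ring A ethylarene that carries a p-tolylsulfinyl group on C7a and the ring B aldehyde. Behind that lie S–C7a (aryl iodide plus sulfinate ester), C5–propenyl (aryl bromide plus alkenylboronate) and C3–CH3 (lateral methylation).
- Enabling feature: in ring A (the benzo ring, C3a to C7a) the benzylic carbon C3 and the aryl carbon C7a are 1,3-related through C3a. One sulfinyl group on C7a can therefore direct lithiation at C3 and afterwards leave from C7a. The C5 propenyl group is para to C7a and delocalises the charge of the substitution intermediate, and the aldehyde C=O of ring B supplies C2 and O1.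
- Forward: ring A is dressed (Br, I, sulfoxide, propenyl, ethyl); one pot then joins it to the aldehyde and closes the only new ring, the dihydrofuran; desilylation ends the route.
- Stereochemistry: the sulfur stereocentre comes from (1R,2S,5R)-menthyl (S)-p-toluenesulfinate. It sets C3 (S) in the key step through an O–Li chelate, C2 (S) follows as the 2,3-trans partner, and the auxiliary leaves in the same step. The (E)-alkene comes from the (E)-propenylboronate.

Key step: step 7

Assumption: the sense of induction at C3 follows the chelate model in step 7, on which the S sulfoxide leads to 3S; atom numbers are those of the benzofuran (O1, C2, C3, C3a, C4–C7, C7a) and ring B is the pendant aryl group.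

**Step 1**
Reactants: 1 2-methoxy-6-methylaniline
Product: 2 4-bromo-2-methoxy-6-methylaniline
Conditions: NBS (1.0 equiv), MeCN, 0 °C to rt
Reagents that add atoms: N-bromosuccinimide, O=C1CCC(=O)N1Br
Why: Electrophilic aromatic bromination of an aniline whose two ortho positions are blocked should go to the carbon para to NH2, which becomes C5.

**Step 2**
Reactants: 2 4-bromo-2-methoxy-6-methylaniline
Product: 4 5-bromo-2-iodo-1-methoxy-3-methylbenzene, via arenediazonium hydrogensulfate 3 (not isolated)
Conditions: NaNO2, H2SO4, MeCN/H2O, 0 °C; then KI, 0 °C to rt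
Reagents that add atoms: potassium iodide, [K+].[I-]
Why: Diazotisation followed by iodide displacement (Sandmeyer-type iodination) should replace NH2 by iodine at the future C7a without touching the bromide.

**Step 3**
Reactants: 4 5-bromo-2-iodo-1-methoxy-3-methylbenzene; 5 (1R,2S,5R)-menthyl (S)-p-toluenesulfinate
Product: 7 (S)-5-bromo-1-methoxy-3-methyl-2-(4-methylphenylsulfinyl)benzene, via arylmagnesium chloride 6 (not isolated)
Conditions: i-PrMgCl·LiCl (1.05 equiv), THF, −20 °C; then added to 5 (1.1 equiv) in toluene, −20 to 0 °C
Reagents that add atoms: none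
Why: Iodine–magnesium exchange is selective for the iodide over the bromide, and the aryl Grignard reagent should displace mentholate from sulfur with inversion (Andersen sulfoxide synthesis), which sets the sulfur stereocentre as S.

**Step 4**
Reactants: 7 (S)-5-bromo-1-methoxy-3-methyl-2-(4-methylphenylsulfinyl)benzene; 8 4,4,5,5-tetramethyl-2-[(E)-prop-1-enyl]-1,3,2-dioxaborolane
Product: 9 (S)-1-methoxy-3-methyl-2-(4-methylphenylsulfinyl)-5-[(E)-prop-1-enyl]benzene
Conditions: Pd(dppf)Cl2 (3 mol %), K3PO4, 1,4-dioxane/H2O, 80 °C
Reagents that add atoms: none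
Why: Suzuki–Miyaura coupling of the unhindered aryl bromide with an alkenylboronate keeps the alkene geometry, so the (E)-propenyl group should be installed intact while the configurationally stable sulfoxide is untouched.

**Step 5**
Reactants: 9 (S)-1-methoxy-3-methyl-2-(4-methylphenylsulfinyl)-5-[(E)-prop-1-enyl]benzene
Product: 11 (S)-1-ethyl-3-methoxy-2-(4-methylphenylsulfinyl)-5-[(E)-prop-1-enyl]benzene, via benzylic lithium 10 (not isolated)
Conditions: LiN(i-Pr)2 (LDA, 1.05 equiv), THF, −78 °C; then MeI, −78 °C
Reagents that add atoms: iodomethane, CI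
Why: Sulfinyl-directed lateral lithiation of the ortho methyl group followed by SN2 methylation should turn CH3 into the ethyl group that holds C3 and its methyl, with no stereocentre formed.

**Step 6**
Reactants: 12 3-hydroxy-4,5-dimethoxybenzaldehyde
Product: 13 3,4-dimethoxy-5-(triisopropylsilyloxy)benzaldehyde
Conditions: TIPSCl, imidazole, DMF, rt
Reagents that add atoms: chlorotriisopropylsilane, CC(C)[Si](Cl)(C(C)C)C(C)C
Why: Silylation of the phenol masks the only acidic proton of ring B with a group that should withstand organolithium and alkoxide conditions.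

**Step 7**
Reactants: 11 (S)-1-ethyl-3-methoxy-2-(4-methylphenylsulfinyl)-5-[(E)-prop-1-enyl]benzene; 13 3,4-dimethoxy-5-(triisopropylsilyloxy)benzaldehyde
Product: 16 [5-[(2S,3S)-7-methoxy-3-methyl-5-[(E)-prop-1-enyl]-2,3-dihydro-1-benzofuran-2-yl]-2,3-dimethoxyphenoxy]triisopropylsilane, via benzylic lithium 14 (not isolated), via lithium alkoxide 15 (not isolated)
Conditions: LiN(i-Pr)2 (LDA, 1.1 equiv), THF, −78 °C; then 13 (1.2 equiv), −78 °C; then DMPU, −78 to 25 °C (40 °C if closure is slow); then H2O
Reagents that add atoms: none
Why: Proposed new method: LDA removes a benzylic proton of the ethyl group with help from the sulfinyl oxygen to give the chelated carbanion 14, which adds to the aldehyde carbon (C2–C3 bond) to give alkoxide 15; the alkoxide oxygen then attacks C7a, ipso to sulfur, and p-toluenesulfenate leaves (O1–C7a bond), either by addition–elimination through a Meisenheimer-type anion or through a cyclic alkoxysulfurane that collapses by ligand coupling, both paths giving the same product. The closest known reaction type is the one-pot addition of ortho-sulfinyl benzyl carbanions to imines followed by intramolecular displacement of the sulfinyl group by the amide nitrogen to give indolines, together with the known addition of such carbanions to aldehydes; the oxygen ring closure is the new element. The dihydrofuran ring closes by 5-exo-trig intramolecular nucleophilic aromatic substitution at C7a. C3 is controlled by the sulfur stereocentre: lithium bridges the sulfinyl oxygen and C3 on the face away from the p-tolyl group, the C3 methyl points away from sulfur, and the lithium-bound aldehyde is delivered to that face; C2 is controlled by the relative topicity of this lithium-bridged addition and, because the addition is reversible, by the faster closure of the alkoxide that leads to the 2,3-trans ring. The step needs benzylic lithiation in preference to metalation of the p-tolyl methyl, the propenyl methyl or an aryl C–H, which chelation to the sulfinyl oxygen should secure, and it needs substitution at C7a only, which the five-membered geometry, the sulfenate leaving group and the charge-delocalising propenyl group para to C7a should secure.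

**Step 8**
Reactants: 16 [5-[(2S,3S)-7-methoxy-3-methyl-5-[(E)-prop-1-enyl]-2,3-dihydro-1-benzofuran-2-yl]-2,3-dimethoxyphenoxy]triisopropylsilane
Product: 17 5-[(2S,3S)-7-methoxy-3-methyl-5-[(E)-prop-1-enyl]-2,3-dihydro-1-benzofuran-2-yl]-2,3-dimethoxyphenol
Conditions: TBAF (1.1 equiv), THF, 0 °C; then H2O
Reagents that add atoms: none
Why: Fluoride-mediated desilylation should free the phenol under conditions that leave the benzylic aryl ether, both stereocentres and the (E)-alkene untouched.

**Compound list**

1 | 2-methoxy-6-methylaniline | Cc1cccc(OC)c1N | starting material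
2 | 4-bromo-2-methoxy-6-methylaniline | Cc1cc(Br)cc(OC)c1N | intermediate
3 | 4-bromo-2-methoxy-6-methylbenzenediazonium hydrogensulfate | Cc1cc(Br)cc(OC)c1[N+]#N.OS(=O)(=O)[O-] | intermediate
4 | 5-bromo-2-iodo-1-methoxy-3-methylbenzene | Cc1cc(Br)cc(OC)c1I | intermediate
5 | (1R,2S,5R)-menthyl (S)-p-toluenesulfinate | C[C@@H]1CC[C@H]([C@@H](C1)O[S@](=O)c1ccc(C)cc1)C(C)C | starting material
6 | (4-bromo-2-methoxy-6-methylphenyl)magnesium chloride | Cc1cc(Br)cc(OC)c1[Mg]Cl | intermediate
7 | (S)-5-bromo-1-methoxy-3-methyl-2-(4-methylphenylsulfinyl)benzene | Cc1cc(Br)cc(OC)c1[S@@](=O)c1ccc(C)cc1 | intermediate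
8 | 4,4,5,5-tetramethyl-2-[(E)-prop-1-enyl]-1,3,2-dioxaborolane | C/C=C/B1OC(C)(C)C(C)(C)O1 | starting material
9 | (S)-1-methoxy-3-methyl-2-(4-methylphenylsulfinyl)-5-[(E)-prop-1-enyl]benzene | C/C=C/c1cc(C)c([S@@](=O)c2ccc(C)cc2)c(OC)c1 | intermediate
10 | lithium salt of the benzylic carbanion of 9 (CH2 on the carbon that becomes C3a) | [Li+].[CH2-]c1cc(/C=C/C)cc(OC)c1[S@@](=O)c1ccc(C)cc1 | intermediate
11 | (S)-1-ethyl-3-methoxy-2-(4-methylphenylsulfinyl)-5-[(E)-prop-1-enyl]benzene | CCc1cc(/C=C/C)cc(OC)c1[S@@](=O)c1ccc(C)cc1 | intermediate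
12 | 3-hydroxy-4,5-dimethoxybenzaldehyde | COc1cc(C=O)cc(O)c1OC | starting material
13 | 3,4-dimethoxy-5-(triisopropylsilyloxy)benzaldehyde | COc1cc(C=O)cc(O[Si](C(C)C)(C(C)C)C(C)C)c1OC | intermediate
14 | lithium salt of the benzylic carbanion of 11 (carbanion at C3, chelated by the sulfinyl oxygen) | [Li+].C[CH-]c1cc(/C=C/C)cc(OC)c1[S@@](=O)c1ccc(C)cc1 | intermediate
15 | lithium (1S,2S)-1-[3,4-dimethoxy-5-(triisopropylsilyloxy)phenyl]-2-[3-methoxy-2-[(S)-4-methylphenylsulfinyl]-5-[(E)-prop-1-enyl]phenyl]propan-1-olate | C/C=C/c1cc(OC)c([S@@](=O)c2ccc(C)cc2)c(c1)[C@H](C)[C@@H](c1cc(O[Si](C(C)C)(C(C)C)C(C)C)c(OC)c(OC)c1)[O-].[Li+] | intermediate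
16 | [5-[(2S,3S)-7-methoxy-3-methyl-5-[(E)-prop-1-enyl]-2,3-dihydro-1-benzofuran-2-yl]-2,3-dimethoxyphenoxy]triisopropylsilane | C/C=C/c1cc(OC)c2c(c1)[C@H](C)[C@@H](c1cc(O[Si](C(C)C)(C(C)C)C(C)C)c(OC)c(OC)c1)O2 | intermediate
17 | 5-[(2S,3S)-7-methoxy-3-methyl-5-[(E)-prop-1-enyl]-2,3-dihydro-1-benzofuran-2-yl]-2,3-dimethoxyphenol | C/C=C/c1cc(OC)c2c(c1)[C@H](C)[C@@H](c1cc(O)c(OC)c(OC)c1)O2 | target

**Step count and risks**

Total steps: 8. Longest linear sequence: 7 steps (steps 1 to 5, 7 and 8, from compound 1).

Most likely to fail:

1. Step 7. The alkoxide may fail to displace the sulfinyl group so that the sequence stalls at the carbinol, the addition may revert on warming, or facial selectivity at C2 may be weak.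
 Fallback with known chemistry, setting out from 11 and 13: 11 is lithiated with LDA at −78 °C, 13 is added and the mixture is quenched cold, which should give the sulfinyl carbinol (1S,2S)-1-[3,4-dimethoxy-5-(triisopropylsilyloxy)phenyl]-2-[3-methoxy-2-[(S)-4-methylphenylsulfinyl]-5-[(E)-prop-1-enyl]phenyl]propan-1-ol F1; either C1 epimer serves. Sulfoxide–lithium exchange with n-BuLi (2.2 equiv, THF, −78 °C), trapping of the aryllithium with B(OMe)3 and oxidation with H2O2/NaOH should give the phenol 2-[(1S,2S)-1-[3,4-dimethoxy-5-(triisopropylsilyloxy)phenyl]-1-hydroxypropan-2-yl]-6-methoxy-4-[(E)-prop-1-enyl]phenol F2. Acid-catalysed cyclodehydration (catalytic p-TsOH, CH2Cl2, 0 °C) then closes the ring by SN1 substitution at C2 through the benzylic cation stabilised by ring B, which should give the 2,3-trans isomer whatever the C2 configuration, and the route is rejoined at 16. C3 keeps the configuration set by the auxiliary. The same acid treatment should also equilibrate a C2-epimeric mixture of 16 to the trans isomer.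

2. Step 5. Deprotonation may compete at the propenyl methyl or the p-tolyl methyl group, and double methylation may occur.
 Fallback, setting out from 7: the lateral lithiation and methylation (LDA, THF, −78 °C; MeI) are run before the propenyl group is present, which should give (S)-5-bromo-1-ethyl-3-methoxy-2-(4-methylphenylsulfinyl)benzene F3. Suzuki–Miyaura coupling of F3 with 8 under the conditions of step 4 then rejoins the route at 11.

3. Step 3. Sulfinyl transfer to the di-ortho-substituted Grignard reagent may be slow, and excess Grignard reagent may erode enantiopurity by ligand exchange at sulfur.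
 Fallback, setting out from 4: CuI-catalysed C–S coupling with 4-methylbenzenethiol (K2CO3, i-PrOH/ethylene glycol, 80 °C), selective for the iodide, should give 5-bromo-1-methoxy-3-methyl-2-(4-methylphenylsulfanyl)benzene F4. Enantioselective sulfoxidation (Kagan oxidation: Ti(Oi-Pr)4, diethyl tartrate of the enantiomer that delivers the S sulfoxide, H2O, cumene hydroperoxide), with upgrade by crystallisation or chromatography on a chiral phase, then rejoins the route at 7.

**Further compounds**

F1 | step 7 | (1S,2S)-1-[3,4-dimethoxy-5-(triisopropylsilyloxy)phenyl]-2-[3-methoxy-2-[(S)-4-methylphenylsulfinyl]-5-[(E)-prop-1-enyl]phenyl]propan-1-ol | C/C=C/c1cc(OC)c([S@@](=O)c2ccc(C)cc2)c(c1)[C@H](C)[C@@H](c1cc(O[Si](C(C)C)(C(C)C)C(C)C)c(OC)c(OC)c1)O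
F2 | step 7 | 2-[(1S,2S)-1-[3,4-dimethoxy-5-(triisopropylsilyloxy)phenyl]-1-hydroxypropan-2-yl]-6-methoxy-4-[(E)-prop-1-enyl]phenol | C/C=C/c1cc(OC)c(O)c(c1)[C@H](C)[C@@H](c1cc(O[Si](C(C)C)(C(C)C)C(C)C)c(OC)c(OC)c1)O
F3 | step 5 | (S)-5-bromo-1-ethyl-3-methoxy-2-(4-methylphenylsulfinyl)benzene | CCc1cc(Br)cc(OC)c1[S@@](=O)c1ccc(C)cc1
F4 | step 3 | 5-bromo-1-methoxy-3-methyl-2-(4-methylphenylsulfanyl)benzene | Cc1cc(Br)cc(OC)c1Sc1ccc(C)cc1
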